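## Retrosynthetic overview

- The target has ring A (pyran O2–C1–C8a–C4a–C4–C3), ring B (carbocycle C4a–C5–C6–C7–C8–C8a) and ring C (δ-lactone on C8). Ring A is made last, by an acid/gold isomerisation of a cage ketone that builds C3–O2–C1 and frees 7-OH and the lactone.
- Ring B is closed by forming C5–C6 (aldol) and C4a–C8a (enol ether onto ketone) between a chloro-enynone enol silane (C3, C4, C4a, C5 plus side chain) and a dihydrofuran aldehyde (C1, C8a, C8, C7, C6 plus lactone).
- Enabling feature: C6(=O)–C5(Cl)=C4a is an enolised 1,3-dicarbonyl (polyketide) unit, and C8a is the α-carbon of the aldehyde-level C1 (enol ether O2–C1=C8a). C5 and C8a are therefore donors and C6 and C4a acceptors, the same polarity as the biosynthetic chain extension and C8a→C4a aldol closure.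
- The dihydrofuran aldehyde carries a temporary O7–C1 ring (masks 7-OH, keeps C1 at aldehyde level, activates C8a). It comes from an acetal cage made by O→C Claisen transfer of the lactone onto a butenolide-derived lactol, which sets C8 from C7. C7 comes from (R)-2-methylglycidol, the lactone from ethyl (S)-3-hydroxybutanoate, the side chain from (S)-2-methylbutan-1-ol.
- Ring order: ring C → butenolide (temporary) → acetal cage (temporary) → ring B (key step) → ring A.

Key step: step 18

Remark: locants are isochromene locants (O2, C1, C3 bearing the dienyl chain, C4, C4a, C5–Cl, C6=O, C7, C8, C8a; lactone O1′, C2′, C3′, C4′, C5′, C6′). C3′ lies between two carbonyls and equilibrates through the enol, so it is assumed to settle under thermodynamic control in the keto form drawn for the target; no step sets it kinetically.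

## Route

**Side-chain nucleophile**

Step 1
Reactants: 1 (S)-2-methylbutan-1-ol
Product: 3 ethyl (S,E)-2,4-dimethylhex-2-enoate, via (S)-2-methylbutanal 2 (not isolated)
Conditions: TEMPO (10 mol %), PhI(OAc)2, CH2Cl2, rt; then Ph3P=C(Me)CO2Et, rt
Reagents that add atoms: ethyl 2-(triphenylphosphoranylidene)propanoate, CCOC(=O)C(C)=P(c1ccccc1)(c1ccccc1)c1ccccc1
Why: Oxidation gives the epimerisable aldehyde 2, which is trapped in the same flask by the stabilised ylide (Wittig reaction, E-selective) before it can racemise; the stereocentre comes from 1.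

Step 2
Reactants: 3 ethyl (S,E)-2,4-dimethylhex-2-enoate
Product: 4 (S,E)-2,4-dimethylhex-2-en-1-ol
Conditions: i-Bu2AlH, CH2Cl2, −78 °C
Reagents that add atoms: none
Why: 1,2-Reduction of the enoate by the aluminium hydride gives the allylic alcohol without touching the alkene or the remote stereocentre.

Step 3
Reactants: 4 (S,E)-2,4-dimethylhex-2-en-1-ol
Product: 5 (S,E)-2,4-dimethylhex-2-enal
Conditions: MnO2, CH2Cl2, rt
Reagents that add atoms: none
Why: Allylic oxidation with MnO2 stops at the enal and does not isomerise the trisubstituted alkene.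

Step 4
Reactants: 5 (S,E)-2,4-dimethylhex-2-enal
Product: 6 trimethyl[(S,3E,5E)-5,7-dimethylnona-3,5-dien-1-yn-1-yl]silane
Conditions: (EtO)2P(O)CH2C≡CSiMe3, LiN(SiMe3)2, THF, −78 → 0 °C
Reagents that add atoms: diethyl [3-(trimethylsilyl)prop-2-yn-1-yl]phosphonate, CCOP(=O)(CC#C[Si](C)(C)C)OCC
Why: Horner–Wadsworth–Emmons olefination with the lithiated propargyl phosphonate should give the new disubstituted alkene with E geometry under the usual thermodynamic control of the oxaphosphetane.

Step 5
Reactants: 6 trimethyl[(S,3E,5E)-5,7-dimethylnona-3,5-dien-1-yn-1-yl]silane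
Product: 7 (S,3E,5E)-5,7-dimethylnona-3,5-dien-1-yne
Conditions: K2CO3, MeOH, rt
Reagents that add atoms: none
Why: Methanolysis of the alkynyl–silicon bond is selective and leaves the diene untouched.

Step 6
Reactants: 7 (S,3E,5E)-5,7-dimethylnona-3,5-dien-1-yne
Product: 9 (S,5E,7E)-1-chloro-7,9-dimethylundeca-5,7-dien-3-yn-2-one, via lithium acetylide 8 (not isolated)
Conditions: n-BuLi, THF, −78 °C; then ClCH2C(O)N(OMe)Me, −78 → −40 °C; inverse quench into cold 1 M HCl
Reagents that add atoms: 2-chloro-N-methoxy-N-methylacetamide, CON(C)C(=O)CCl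
Why: Acylation of the acetylide with the Weinreb amide stops at the ketone because the chelated tetrahedral adduct survives until the acidic quench, which also keeps the liberated amine from adding to the ynone.

Step 7
Reactants: 9 (S,5E,7E)-1-chloro-7,9-dimethylundeca-5,7-dien-3-yn-2-one
Product: 10 {[(1Z,5E,7E,9S)-1-chloro-7,9-dimethylundeca-1,5,7-trien-3-yn-2-yl]oxy}trimethylsilane
Conditions: Me3SiOTf, Et3N, CH2Cl2, −78 → 0 °C; used crude
Reagents that add atoms: trimethylsilyl trifluoromethanesulfonate, C[Si](C)(C)OS(=O)(=O)C(F)(F)F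
Why: Soft enolisation of the only enolisable position (C5) gives the enol silane, expected as the Z isomer; its geometry is irrelevant because C5 becomes sp2 in the target.

**Lactone**

Step 8
Reactants: 11 ethyl (S)-3-hydroxybutanoate
Product: 12 tert-butyl (S)-5-hydroxy-3-oxohexanoate
Conditions: t-BuOAc, LiN(i-Pr)2 (3.3 equiv), THF, −78 → −20 °C; aq. NH4Cl
Reagents that add atoms: tert-butyl acetate, CC(=O)OC(C)(C)C
Why: Crossed Claisen condensation with excess lithium enolate (the free hydroxyl is carried as its alkoxide) extends the chain without touching the carbinol stereocentre.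

Step 9
Reactants: 12 tert-butyl (S)-5-hydroxy-3-oxohexanoate
Product: 13 (S)-6-methyldihydro-2H-pyran-2,4(3H)-dione
Conditions: CF3CO2H, CH2Cl2, 0 °C → rt
Reagents that add atoms: none
Why: Acid cleaves the tert-butyl ester and the δ-hydroxyl lactonises onto C2′ by acyl substitution, so C6′ keeps its configuration.

**Core fragment**

Step 10
Reactants: 14 (R)-2-methylglycidol
Product: 15 (S)-tert-butyl[(2-methyloxiran-2-yl)methoxy]diphenylsilane
Conditions: t-BuPh2SiCl, imidazole, CH2Cl2, 0 °C → rt
Reagents that add atoms: tert-butyl(chloro)diphenylsilane, CC(C)(C)[Si](Cl)(c1ccccc1)c1ccccc1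
Why: Silylation of the primary alcohol installs the bulky group that later shields one face at C8; the quaternary centre (future C7) is untouched and only its descriptor changes.

Step 11
Reactants: 15 (S)-tert-butyl[(2-methyloxiran-2-yl)methoxy]diphenylsilane
Product: 17 (5S)-5-{[(tert-butyldiphenylsilyl)oxy]methyl}-5-methyl-3-(phenylselanyl)dihydrofuran-2(3H)-one, via hydroxy acid 16 (not isolated)
Conditions: PhSeCH2CO2H, LiN(i-Pr)2 (2.2 equiv), THF, −78 → 0 °C; then 15, 0 °C → rt; then AcOH, 60 °C
Reagents that add atoms: (phenylselanyl)acetic acid, OC(=O)C[Se]c1ccccc1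
Why: The carboxylic acid dianion opens the 2,2-disubstituted epoxide at its CH2 carbon (SN2), and the tertiary γ-hydroxy acid lactonises on acidification, so no bond at the quaternary centre is broken.

Step 12
Reactants: 17 selenolactone
Product: 18 (S)-5-{[(tert-butyldiphenylsilyl)oxy]methyl}-5-methylfuran-2(5H)-one
Conditions: H2O2 (30 % aq.), pyridine, CH2Cl2, 0 °C → rt
Reagents that add atoms: none
Why: Selenoxide syn-elimination can only use the ring CH2 hydrogens and therefore gives the endocyclic butenolide.

Step 13
Reactants: 18 butenolide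
Product: 19 (5S)-5-{[(tert-butyldiphenylsilyl)oxy]methyl}-5-methyl-2,5-dihydrofuran-2-ol (anomer mixture)
Conditions: i-Bu2AlH (1.1 equiv), CH2Cl2, −78 °C; aq. KNaC4H4O6
Reagents that add atoms: none
Why: Partial reduction of the lactone stops at the lactol, which cannot dehydrate to a furan because C5 is quaternary; C1 is now at the aldehyde level.

Step 14
Reactants: 19 lactol; 13 (S)-6-methyldihydro-2H-pyran-2,4(3H)-dione
Product: 22 cage acetal (C1 bonded to O7 and O4′; TBDPS ether), via mixed acetal 20 (not isolated), via Claisen product 21 (not isolated)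
Conditions: PPh3, DIAD, THF, 0 °C → rt; then PhMe, Eu(fod)3 (5 mol %), 80 °C; then PPTS (cat.), rt
Reagents that add atoms: none
Why: Mitsunobu O-alkylation of the acidic lactone enol gives the allyl vinyl ether 20, and its Claisen rearrangement moves C3′ suprafacially from O4′–C1 to C8; the anomers should interconvert under the mild Lewis acid and the one whose transition state keeps the lactone anti to CH2OTBDPS (syn to methyl) should rearrange faster, which sets C8, after which the enol O–H adds to the new enol ether to close the cage.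

Step 15
Reactants: 22 cage acetal (TBDPS ether)
Product: 23 cage acetal primary alcohol
Conditions: Bu4NF, AcOH, THF, 0 °C → rt
Reagents that add atoms: none
Why: Buffered fluoride removes the silyl ether while the acetal cage, which has no acidic C–H and no free carbonyl, stays intact.

Step 16
Reactants: 23 cage acetal primary alcohol
Product: 24 cage acetal aldehyde
Conditions: Dess–Martin periodinane, NaHCO3, CH2Cl2, rt
Reagents that add atoms: none
Why: Dess–Martin oxidation gives the non-enolisable aldehyde (C6) next to the quaternary C7 under neutral conditions that the acetal tolerates.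

Step 17
Reactants: 24 cage acetal aldehyde
Product: 25 dihydrofuran aldehyde with the lactone as its triethylsilyl enol ether
Conditions: Et3SiOTf, Et3N, CH2Cl2, −78 → −20 °C; filtered through Et3N-deactivated silica and used at once
Reagents that add atoms: triethylsilyl trifluoromethanesulfonate, CC[Si](CC)(CC)OS(=O)(=O)C(F)(F)F
Why: Silyl triflate/amine converts the acetal into an enol ether by expelling the better leaving group (the vinylogous carboxylate O4′, which ends up silylated) and deprotonating C8a; this unmasks C8a as a nucleophile while the lactone stays masked and O7 stays protected in the ring.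

**Key step and endgame**

Step 18
Reactants: 25 dihydrofuran aldehyde with lactone silyl enol ether; 10 chloro-enynone enol silane
Product: 27 cage diol (C6–OH and C4a–OH; mixture at C4a, C5 and C6), via aldol adduct 26 (not isolated)
Conditions: 10 (2 equiv), BF3·OEt2 (2.5 equiv), 2,6-di-tert-butyl-4-methylpyridine (0.3 equiv), CH2Cl2, −78 → −30 °C; aq. NaHCO3
Reagents that add atoms: none
Why: Proposed new method: BF3 activates the aldehyde of 25 and enol silane 10 adds (Mukaiyama aldol, C5–C6) to give aldolate 26, whose BF3-bound ynone carbonyl C4a is then attacked by the internal dihydrofuran carbon C8a (Prins-type enol-ether/ketone addition, C4a–C8a), and the O7-stabilised oxocarbenium ion at C1 is captured by the neighbouring silyl enol ether oxygen O4′ with loss of the silyl group, re-forming the acetal cage; the closest known reaction types are the Mukaiyama aldol addition and Lewis-acid-promoted aldol/Prins cascades of cyclic enol ethers with carbonyl groups, which have not been run as one domino on this substrate class. Ring B (C4a–C5–C6–C7–C8–C8a) closes 6-(enolexo)-exo-trig, and the pyran ring of the cage (O4′–C1–C8a–C8–C3′=C4′) closes 6-exo-trig by oxygen attack on the oxocarbenium ion. C8a is set by the tether, because C4a can only reach the dihydrofuran face that carries C6 (anti to C3′ on C8), and C1 is fixed by the bridge; C4a, C5 and C6 form as mixtures and are all erased later. The step needs the aldehyde to react with 10 before the internal enol ether does anything, which is secured by the excess of the unhindered, more nucleophilic 10, by the impossibility of an internal C8a→C6 closure (four-membered ring) and by the hindered pyridine that suppresses proton-initiated enol-ether oligomerisation. It also needs C8a to add 1,2 to C4a and not to C3 (eight-membered ring), and C5 must not attack C1, which holds because C1 is an enol-ether carbon that becomes electrophilic only after the C4a–C8a bond exists.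

Step 19
Reactants: 27 cage diol
Product: 28 cage ketone (C6=O; tertiary propargylic C4a–OH retained)
Conditions: Dess–Martin periodinane, NaHCO3, CH2Cl2, 0 °C → rt
Reagents that add atoms: none
Why: Only the secondary C6 carbinol can be oxidised, which removes the C6 stereocentre and sets up the β-hydroxy ketone for elimination.

Step 20
Reactants: 28 cage ketone
Product: 29 CNP0584120.1, (7S,8S)-5-chloro-3-[(1E,3E,5S)-3,5-dimethylhepta-1,3-dien-1-yl]-7-hydroxy-7-methyl-8-[(3R,6S)-6-methyl-2,4-dioxooxan-3-yl]-7,8-dihydro-6H-isochromen-6-one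
Conditions: Au(OAc)3 (5 mol %), CF3CO2H (1 equiv), wet ClCH2CH2Cl, rt
Reagents that add atoms: none
Why: A net isomerisation: gold/acid-promoted Meyer–Schuster transposition moves the C4a oxygen to C3, acid opens the acetal cage, the C3 oxygen closes onto C1 (6-endo, as in 2-alkynylbenzaldehyde cycloisomerisations) and loss of the C5 proton gives the neutral pyranylidene ketone, releasing 7-OH and the free lactone; C7, C8 and C6′ are not touched and C3′ equilibrates as stated in the remark.

## Compound list

1 | (S)-2-methylbutan-1-ol | CC[C@H](C)CO | starting material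
2 | (S)-2-methylbutanal | CC[C@H](C)C=O | intermediate
3 | ethyl (S,E)-2,4-dimethylhex-2-enoate | CC[C@H](C)/C=C(C)/C(=O)OCC | intermediate
4 | (S,E)-2,4-dimethylhex-2-en-1-ol | CC[C@H](C)/C=C(C)/CO | intermediate
5 | (S,E)-2,4-dimethylhex-2-enal | CC[C@H](C)/C=C(C)/C=O | intermediate
6 | trimethyl[(S,3E,5E)-5,7-dimethylnona-3,5-dien-1-yn-1-yl]silane | CC[C@H](C)/C=C(C)/C=C/C#C[Si](C)(C)C | intermediate
7 | (S,3E,5E)-5,7-dimethylnona-3,5-dien-1-yne | CC[C@H](C)/C=C(C)/C=C/C#C | intermediate
8 | lithium acetylide of 7 | CC[C@H](C)/C=C(C)/C=C/C#C[Li] | intermediate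
9 | (S,5E,7E)-1-chloro-7,9-dimethylundeca-5,7-dien-3-yn-2-one | CC[C@H](C)/C=C(C)/C=C/C#CC(=O)CCl | intermediate
10 | {[(1Z,5E,7E,9S)-1-chloro-7,9-dimethylundeca-1,5,7-trien-3-yn-2-yl]oxy}trimethylsilane | CC[C@H](C)/C=C(C)/C=C/C#C/C(O[Si](C)(C)C)=C/Cl | intermediate
11 | ethyl (S)-3-hydroxybutanoate | CCOC(=O)C[C@H](C)O | starting material
12 | tert-butyl (S)-5-hydroxy-3-oxohexanoate | CC(C)(C)OC(=O)CC(=O)C[C@H](C)O | intermediate
13 | (S)-6-methyldihydro-2H-pyran-2,4(3H)-dione | C[C@H]1CC(=O)CC(=O)O1 | intermediate
14 | (R)-2-methylglycidol, (R)-(2-methyloxiran-2-yl)methanol | OC[C@@]1(C)OC1 | starting material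
15 | (S)-tert-butyl[(2-methyloxiran-2-yl)methoxy]diphenylsilane | CC(C)(C)[Si](c1ccccc1)(c1ccccc1)OC[C@@]1(C)OC1 | intermediate
16 | (4S)-5-[(tert-butyldiphenylsilyl)oxy]-4-hydroxy-4-methyl-2-(phenylselanyl)pentanoic acid (C2 epimers) | CC(C)(C)[Si](c1ccccc1)(c1ccccc1)OC[C@@](C)(O)CC([Se]c1ccccc1)C(=O)O | intermediate
17 | (5S)-5-{[(tert-butyldiphenylsilyl)oxy]methyl}-5-methyl-3-(phenylselanyl)dihydrofuran-2(3H)-one (C3 epimers) | CC(C)(C)[Si](c1ccccc1)(c1ccccc1)OC[C@@]1(C)OC(=O)C([Se]c2ccccc2)C1 | intermediate
18 | (S)-5-{[(tert-butyldiphenylsilyl)oxy]methyl}-5-methylfuran-2(5H)-one | CC(C)(C)[Si](c1ccccc1)(c1ccccc1)OC[C@@]1(C)OC(=O)C=C1 | intermediate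
19 | (5S)-5-{[(tert-butyldiphenylsilyl)oxy]methyl}-5-methyl-2,5-dihydrofuran-2-ol (anomers) | CC(C)(C)[Si](c1ccccc1)(c1ccccc1)OC[C@@]1(C)OC(O)C=C1 | intermediate
20 | mixed acetal: (6S)-6-methyl-5,6-dihydro-2H-pyran-2-one carrying at O4′ the 2,5-dihydrofuran-2-yl group of 19 (anomers at C1) | CC(C)(C)[Si](c1ccccc1)(c1ccccc1)OC[C@@]1(C)OC(OC2=CC(=O)O[C@@H](C)C2)C=C1 | intermediate
21 | Claisen product: 2,3-dihydrofuran (O7–C1=C8a) with C8 bonded to C3′ of the enolised lactone, C3′ syn to the C7 methyl | CC(C)(C)[Si](c1ccccc1)(c1ccccc1)OC[C@@]1(C)OC=C[C@@H]1C1=C(O)C[C@H](C)OC1=O | intermediate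
22 | cage acetal: dioxabicyclo[3.2.1]octene in which acetal C1 carries O7 and O4′, C8 carries C3′, C7 carries methyl (syn to C3′) and CH2OTBDPS; fused at C3′=C4′ to the (S)-6′-methyl-5′,6′-dihydropyran-2′-one | CC(C)(C)[Si](c1ccccc1)(c1ccccc1)OC[C@@]1(C)O[C@H]2C[C@@H]1C1=C(O2)C[C@H](C)OC1=O | intermediate
23 | cage acetal primary alcohol (22 without the silyl group) | OC[C@@]1(C)O[C@H]2C[C@@H]1C1=C(O2)C[C@H](C)OC1=O | intermediate
24 | cage acetal aldehyde (C6 = CHO on C7) | O=C[C@@]1(C)O[C@H]2C[C@@H]1C1=C(O2)C[C@H](C)OC1=O | intermediate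
25 | dihydrofuran aldehyde: 2,3-dihydrofuran (O7–C1=C8a) with C7 bearing methyl and CHO, C8 bearing the lactone as its 4′-O-triethylsilyl enol ether | O=C[C@@]1(C)OC=C[C@@H]1C1=C(O[Si](CC)(CC)CC)C[C@H](C)OC1=O | intermediate
26 | aldol adduct: 25 with C6 now CH(OH) bonded to C5HCl–C4a(=O)–C≡C–dienyl (drawn as free alcohol; C5, C6 epimers) | CC[C@H](C)/C=C(C)/C=C/C#CC(=O)C(Cl)C(O)[C@@]1(C)OC=C[C@@H]1C1=C(O[Si](CC)(CC)CC)C[C@H](C)OC1=O | intermediate
27 | cage diol: ring B closed (C4a(OH)(alkynyl)–C5HCl–C6H(OH)–C7–C8–C8a) on the face of the tetrahydrofuran opposite to the acetal/lactone bridge; mixture at C4a, C5, C6 | CC[C@H](C)/C=C(C)/C=C/C#CC1(O)C(Cl)C(O)[C@@]2(C)O[C@H]3[C@@H]1[C@@H]2C1=C(O3)C[C@H](C)OC1=O | intermediate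
28 | cage ketone (27 with C6=O; mixture at C4a, C5) | CC[C@H](C)/C=C(C)/C=C/C#CC1(O)C(Cl)C(=O)[C@@]2(C)O[C@H]3[C@@H]1[C@@H]2C1=C(O3)C[C@H](C)OC1=O | intermediate
29 | CNP0584120.1, (7S,8S)-5-chloro-3-[(1E,3E,5S)-3,5-dimethylhepta-1,3-dien-1-yl]-7-hydroxy-7-methyl-8-[(3R,6S)-6-methyl-2,4-dioxooxan-3-yl]-7,8-dihydro-6H-isochromen-6-one | CC[C@H](C)/C=C(C)/C=C/C1=CC2=C(Cl)C(=O)[C@@](C)(O)[C@@H]([C@@H]3C(=O)C[C@H](C)OC3=O)C2=CO1 | target

## Totals and risks

Total step count: 20. Longest linear sequence: 11 steps (14 → 29, steps 10–20).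

Steps most likely to fail:

1. Step 18 (Proposed new method). Possible failures are cationic oligomerisation of the dihydrofuran under BF3, an intermolecular enol-ether/aldehyde reaction outrunning the aldol, arrest after the aldol stage, or capture of the oxocarbenium ion by the C6 oxygen instead of O4′, which would tie up the hydroxyl needed in step 19. Fallback, setting out from 25 and 9 and returning at 27: make the two bonds in separate, individually known reactions. A boron aldol (n-Bu2BOTf, Et3N, CH2Cl2, −78 °C, with the boron enolate of 9 formed first) gives aldol adduct 26 in isolated form. TESCl/imidazole then caps the C6 oxygen to give the bis-silyl compound F1. A separate Prins-type ring closure (Me3SiOTf cat., 2,6-di-tert-butylpyridine, −78 °C) with the C6 oxygen blocked gives the C6-O-silyl cage F2, and HF·pyridine releases 27.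

2. Step 14. Possible failures are C-alkylation of the lactone at C3′ by the anomeric electrophile, ionisation of the mixed acetal with recombination at C1, or poor facial control at C8 if the anomers do not interconvert. Fallback, setting out from 18 and 13 and returning at 22: base-catalysed Michael addition of 13 to butenolide 18 (DBU, MeCN, 40 °C) anti to the silyloxymethyl group gives the γ-lactone adduct F3. The dione is then protected as its lithium enolate (LiN(SiMe3)2, 1 equiv) and i-Bu2AlH (−78 °C) reduces only the γ-lactone to the lactol F4, which closes to 22 with PPTS.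

3. Step 20. Possible failures are 5-exo closure or allene formation at the propargylic centre, an acid-promoted α-ketol shift at C6/C7, or incomplete transfer of C1 from the lactone oxygen to O2. Fallback, setting out from 28 and returning at 29: replace the single gold/acid cascade by two known steps without oxygen transposition. TsOH·H2O in wet THF hydrolyses the acetal and eliminates the β-hydroxyl to give the open hydroxymethylene chloro-enynone F5 (in equilibrium with its lactol). AgNO3 (cat.) in acetone then effects the 6-endo cycloisomerisation of the 2-alkynyl vinylogous acid, with O2 taken from the C1 oxygen, to give 29.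

## Further compounds

F1 | step 18 | C6-O-triethylsilyl ether of aldol adduct 26 | CC[C@H](C)/C=C(C)/C=C/C#CC(=O)C(Cl)C(O[Si](CC)(CC)CC)[C@@]1(C)OC=C[C@@H]1C1=C(O[Si](CC)(CC)CC)C[C@H](C)OC1=O
F2 | step 18 | C6-O-triethylsilyl ether of cage diol 27 | CC[C@H](C)/C=C(C)/C=C/C#CC1(O)C(Cl)C(O[Si](CC)(CC)CC)[C@@]2(C)O[C@H]3[C@@H]1[C@@H]2C1=C(O3)C[C@H](C)OC1=O
F3 | step 14 | Michael adduct: γ-butyrolactone (O7–C1(=O)–C8aH2–C8–C7) with C8 bonded to C3′ of the enolised lactone, anti to CH2OTBDPS | CC(C)(C)[Si](c1ccccc1)(c1ccccc1)OC[C@@]1(C)OC(=O)C[C@@H]1C1=C(O)C[C@H](C)OC1=O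
F4 | step 14 | lactol of F3 (C1 hemiacetal) | CC(C)(C)[Si](c1ccccc1)(c1ccccc1)OC[C@@]1(C)OC(O)C[C@@H]1C1=C(O)C[C@H](C)OC1=O
F5 | step 20 | open form of 29: 4-alkynyl-3-chloro-6-(hydroxymethylene)cyclohex-3-en-2-one carrying the C7 carbinol and the C8 lactone | CC[C@H](C)/C=C(C)/C=C/C#CC1=C(Cl)C(=O)[C@@](C)(O)[C@@H](C2C(=O)C[C@H](C)OC2=O)C1=CO
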